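Guaiane numbering is used. Everything rests on the C7–C8 bond of the cycloheptane ring B (C1, C5–C10): C13=C11–C7–C8–O8 is a homoallylic alcohol, C7 being the allylic carbon of the α-methylene lactone ring A (O6, C6, C7, C11, C12) and C8 a carbinol. An intramolecular indium Barbier allylation therefore closes ring B, sets C7 and C8 and unveils the exocyclic methylene in one operation, while two C7 bromide epimers converge. The precursor is a cis-1,2-disubstituted cyclopentane obtained by ozonolysis of an enantioselective Diels–Alder cyclohexene: that six-membered ring is cut at C6=C8 and re-closed around the inserted C7. The strained C4–O–C14 enol ether bridge is made last.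

Key step: step 13

Convention: all intermediates carry the guaiane locants of the target (C11–C13 lactone carbons, C14 on C10, C15 on C4); α is the face of H-1 and H-5.
Assumption: the (R)-oxazaborolidine antipode is taken to deliver adduct 9; should its facial preference be the opposite, the (S)-antipode is used instead.
Assumption: the alkene geometry of 5, the C7 bromide epimers of 22–24 and the C14 anomers of 31–32 do not matter for the outcome; the SMILES leave C7 and C14 open there.

Step 1
Reactants: 1 (tributylstannyl)methanol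
Product: 2 tributyl[(4-methoxybenzyloxy)methyl]stannane
Conditions: NaH, 4-methoxybenzyl chloride, Bu4NI (cat.), THF–DMF, 0 → 25 °C
Reagents that add atoms: 4-methoxybenzyl chloride COc1ccc(CCl)cc1
Why: Williamson etherification of the stannylmethanol gives the precursor of a protected hydroxymethyl anion (C15); no stereocentre is formed.

Step 2
Reactants: 3 methyl 2-(bromomethyl)acrylate
Product: 5 methyl (Z)-3-bromo-2-(bromomethyl)acrylate, via tribromide 4 (not isolated)
Conditions: Br2, CH2Cl2, 0 °C; then Et3N, 0 → 25 °C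
Reagents that add atoms: bromine BrBr
Why: Bromine addition to the acrylate followed by E2 loss of HBr (tertiary bromide, hydrogen from a CH2Br group) gives the γ-bromo allylic bromide that later supplies C7, C11, C12 and C13; no stereocentre.

Step 3
Reactants: 6 but-3-en-2-one
Product: 7 2-(triisopropylsilyloxy)buta-1,3-diene
Conditions: i-Pr3SiOTf, Et3N, Et2O, 0 °C
Reagents that add atoms: triisopropylsilyl trifluoromethanesulfonate CC(C)[Si](C(C)C)(C(C)C)OS(=O)(=O)C(F)(F)F
Why: Soft enolisation and O-silylation of the methyl ketone give the 2-silyloxy diene (C10, C9, C8, C6); no stereocentre.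

Step 4
Reactants: 7 2-(triisopropylsilyloxy)buta-1,3-diene; 8 cyclopent-2-en-1-one
Product: 9 (3aS,7aR)-5-(triisopropylsilyloxy)-2,3,3a,4,7,7a-hexahydro-1H-inden-1-one
Conditions: (R)-3,3-diphenyl-1-(2-methylphenyl)tetrahydro-1H,3H-pyrrolo[1,2-c][1,3,2]oxazaborole (20 mol %), HNTf2 (18 mol %), CH2Cl2, −78 → −40 °C
Reagents that add atoms: none
Why: Catalytic enantioselective Diels–Alder reaction in which the protonated oxazaborolidine shields one enone face, suprafacial addition makes C1 and C5 cis (both H α), and the usual para regiochemistry puts the silyloxy carbon at C9.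

Step 5
Reactants: 9 cis-fused Diels–Alder ketone; 2 tributyl[(4-methoxybenzyloxy)methyl]stannane
Product: 11 4β-hydroxy-4α-[(4-methoxybenzyloxy)methyl] cis-bicyclic silyl enol ether, via lithium reagent 10 (not isolated)
Conditions: 2, n-BuLi, THF, −78 °C; CeCl3, −78 °C; then 9; sat. aq NH4Cl
Reagents that add atoms: none
Why: Tin–lithium exchange gives the α-alkoxymethyllithium, whose cerium reagent adds 1,2 to the cyclopentanone from the convex α face (anti to C6), so O4 is β and C15 is α.

Step 6
Reactants: 11 tertiary alcohol silyl enol ether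
Product: 12 cis-bicyclic enone (C9 ketone conjugated to C6=C8)
Conditions: Pd(OAc)2 (10 mol %), O2 (1 atm), DMSO, 50 °C
Reagents that add atoms: none
Why: Saegusa–Ito oxidation, in which palladation at C8 and β-hydride loss from C6 place the alkene at C6=C8; no stereocentre changes.

Step 7
Reactants: 12 cis-bicyclic enone; 13 trimethyl orthoformate
Product: 16 10α-(dimethoxymethyl) enone, via bis(trimethylsilyl) dienol ether 14 (not isolated), via C4 silyl ether 15 (not isolated)
Conditions: LDA (2.2 equiv), THF, −78 °C; Me3SiCl; then 13, TMSOTf (10 mol %), CH2Cl2, −78 °C; citric acid, MeOH, 0 °C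
Reagents that add atoms: none
Why: Kinetic α′-deprotonation at C10, silylation and Mukaiyama-type alkylation by the dimethoxycarbenium ion install C14 from the convex α face; this C10 centre is provisional and is re-set in step 15.

Step 8
Reactants: 16 10α-(dimethoxymethyl) enone
Product: 17 9β-allylic alcohol
Conditions: NaBH4, CeCl3·7H2O, MeOH, −78 → −20 °C
Reagents that add atoms: none
Why: Luche 1,2-reduction, with hydride arriving along the axial α trajectory of the half-chair (C14 equatorial), gives the equatorial 9β-alcohol.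

Step 9
Reactants: 17 9β-allylic alcohol
Product: 18 9α-allylic acetate
Conditions: AcOH, PPh3, DIAD, toluene–THF, 0 → 25 °C
Reagents that add atoms: acetic acid CC(=O)O
Why: Mitsunobu reaction, in which acetate displaces the activated 9β-oxygen by SN2 with inversion to give the 9α-acetate of the target; the tertiary C4 alcohol is inert.

Step 10
Reactants: 18 9α-allylic acetate
Product: 20 C6 aldehyde with C8 masked as 1,3-dimethylimidazolidin-2-yl, via dialdehyde 19 (not isolated)
Conditions: O3, CH2Cl2–MeOH (9:1), −78 °C; Me2S, −78 → 0 °C; then MeNHCH2CH2NHMe (1.05 equiv), MgSO4, CH2Cl2, 0 °C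
Reagents that add atoms: ozone [O-][O+]=O; N,N′-dimethylethane-1,2-diamine CNCCNC
Why: Ozonolysis cuts the only alkene (C6=C8), and the 1,2-diamine should condense selectively with the more electrophilic, less hindered α-acetoxy aldehyde C8 to a cyclic aminal, leaving the neopentyl-like C6 aldehyde free; no stereocentre is touched.

Step 11
Reactants: 20 aldehyde aminal; 5 methyl (Z)-3-bromo-2-(bromomethyl)acrylate
Product: 22 C6 bromohydrin (C6 as in the target; both C7 bromide epimers), via allylindium dibromide 21 (not isolated)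
Conditions: 5 (1.5 equiv), In powder (1.0 equiv), THF, 25 °C, 1 h; then 20, 0 → 25 °C; aq NaHCO3
Reagents that add atoms: none
Why: Barbier-type allylation in which the γ-bromoallylindium adds through its γ carbon (SE2′) to the C6 aldehyde held in a six-membered chelate with the C4 hydroxyl (1,3-chelation control), attack anti to the C1 side chain giving the target C6 configuration, while both C7 epimers are carried on.

Step 12
Reactants: 22 C6 bromohydrin
Product: 23 6-O-triethylsilyl ether
Conditions: Et3SiCl, imidazole, DMAP (cat.), DMF, 0 °C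
Reagents that add atoms: chlorotriethylsilane CC[Si](CC)(CC)Cl
Why: Silylation of the secondary C6 alcohol (the tertiary C4 alcohol is too hindered) blocks lactonisation and β-elimination in the next step; no stereocentre changes.

Step 13
Reactants: 23 6-O-triethylsilyl allylic bromide aminal
Product: 26 cis-hydroazulene 8β-alcohol (H-7α; methyl acrylate on C7), via free C8 aldehyde 24 (not isolated), via allylindium dibromide 25 (not isolated)
Conditions: In powder (3 equiv), THF–sat. aq NH4Cl (1:1), 0.005 M, 25 °C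
Reagents that add atoms: water O
Why: Barbier allylation: indium inserts into the allylic C7–Br bond of either epimer and, once the aqueous NH4Cl has hydrolysed the aminal, the 2-(methoxycarbonyl)allylindium adds through C7 (SE2′) to the C8 aldehyde. The closest known reaction type is the intramolecular indium- or zinc-mediated Barbier cyclisation of 2-(bromomethyl)acrylates onto aldehydes. Ring B closes as a seven-membered carbocycle in the 7-exo-trig mode at the carbonyl carbon, γ-attack being preferred over the nine-membered α-mode. C7 is controlled by allylic 1,3-strain: H-6 eclipses the C7=C11 plane, the silyloxy group and C5 lie on opposite faces, and the aldehyde tethered through C5 can only reach the C5 face, which gives H-7α (trans to H-6). C8 is controlled by a chair Zimmerman–Traxler transition state of the fluxional allylindium in its more stable geometry (C6 cis to CH2In, trans to the ester) with C9 equatorial, which places O8 cis to C11 (8β). The step needs γ-regioselectivity, one aldehyde face and survival of the open hydroxy ester, and these should be secured by ring size, by the convergence of both C7 bromides on one allylmetal and by the neutral aqueous medium.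

Step 14
Reactants: 26 cis-hydroazulene 8β-alcohol; 27 (R)-2-methylbutanoic acid
Product: 28 8β-[(R)-2-methylbutanoyl] ester
Conditions: 27 (2 equiv), DIC, DMAP (0.2 equiv), CH2Cl2, 0 → 25 °C
Reagents that add atoms: none
Why: Steglich esterification acylates the only secondary alcohol with retention at C8, the tertiary C4 hydroxyl being unreactive and the α-stereocentre of the acid being kept under carbodiimide activation.

Step 15
Reactants: 28 8β-ester
Product: 31 12,6α-lactone with O4–C14 bridged cyclic methyl acetal, via C6 alcohol 29 (not isolated), via lactone dimethyl acetal 30 (not isolated)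
Conditions: CSA (0.2 equiv), MeOH, 0 → 25 °C; evaporate; CSA (0.1 equiv), 4 Å MS, CH2Cl2, 35 °C
Reagents that add atoms: none
Why: Acid-catalysed cascade of silyl ether methanolysis, lactonisation of O6 onto the acrylate (trans-fused lactone, C6 and C7 unchanged) and intramolecular transacetalisation, in which only the C10 epimer with C14 on the β face can be bridged by O4, so C10 equilibrates through the enol ether and funnels into one cyclic acetal.

Step 16
Reactants: 31 bridged cyclic acetal lactone
Product: 32 15-alcohol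
Conditions: DDQ, CH2Cl2–pH 7 buffer (10:1), 0 °C
Reagents that add atoms: none
Why: Oxidative cleavage of the 4-methoxybenzyl ether by DDQ (benzylic hydride abstraction, hydrolysis of the oxocarbenium ion) frees the C15 hydroxyl without touching esters, lactone or acetal.

Step 17
Reactants: 32 15-alcohol
Product: 34 target 9α-acetoxy-15-hydroxy-8β-[(R)-2-methylbutanoyloxy]-4β,14-epoxy-1αH,5αH-guaia-10(14),11(13)-dien-12,6α-olide, via C15 trimethylsilyl ether 33 (not isolated)
Conditions: TMSOTf (3 equiv), i-Pr2NEt (6 equiv), CH2Cl2, −78 → −20 °C; then Et3N·3HF, THF, 0 °C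
Reagents that add atoms: none
Why: Acetal-to-enol-ether elimination in which TMSOTf ionises the anomeric methoxy group to the cyclic oxocarbenium ion and the amine removes H-10 to give the C10=C14 enol ether, the transient C15 silyl ether then being cleaved by fluoride.

Compound list
1 | (tributylstannyl)methanol | CCCC[Sn](CCCC)(CCCC)CO | starting material
2 | tributyl[(4-methoxybenzyloxy)methyl]stannane | CCCC[Sn](CCCC)(CCCC)COCc1ccc(OC)cc1 | intermediate
3 | methyl 2-(bromomethyl)acrylate | COC(=O)C(=C)CBr | starting material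
4 | methyl 2,3-dibromo-2-(bromomethyl)propanoate | COC(=O)C(Br)(CBr)CBr | intermediate
5 | methyl (Z)-3-bromo-2-(bromomethyl)acrylate | COC(=O)/C(CBr)=C/Br | intermediate
6 | but-3-en-2-one | CC(=O)C=C | starting material
7 | 2-(triisopropylsilyloxy)buta-1,3-diene | C=CC(=C)O[Si](C(C)C)(C(C)C)C(C)C | intermediate
8 | cyclopent-2-en-1-one | O=C1C=CCC1 | starting material
9 | (3aS,7aR)-5-(triisopropylsilyloxy)-2,3,3a,4,7,7a-hexahydro-1H-inden-1-one; cis-fused; ketone carbon = C4; H-1 and H-5 α | O=C1CC[C@H]2CC(O[Si](C(C)C)(C(C)C)C(C)C)=CC[C@@H]12 | intermediate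
10 | [(4-methoxybenzyloxy)methyl]lithium | [Li]COCc1ccc(OC)cc1 | intermediate
11 | cis-bicyclic tertiary alcohol: 4β-OH; 4α-CH2O-(4-methoxybenzyl); C8=C9 triisopropylsilyl enol ether | COc1ccc(COC[C@]2(O)CC[C@H]3CC(O[Si](C(C)C)(C(C)C)C(C)C)=CC[C@@H]23)cc1 | intermediate
12 | cis-bicyclic enone: C9 ketone; C6=C8 alkene; 4β-OH; 4α-CH2O-(4-methoxybenzyl) | COc1ccc(COC[C@]2(O)CC[C@H]3CC(=O)C=C[C@@H]23)cc1 | intermediate
13 | trimethyl orthoformate | COC(OC)OC | starting material
14 | 4-O,9-O-bis(trimethylsilyl) cross-conjugated dienol ether (C10=C9–C8=C6) of 12 | COc1ccc(COC[C@]2(O[Si](C)(C)C)CC[C@H]3C=C(O[Si](C)(C)C)C=C[C@@H]23)cc1 | intermediate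
15 | 4-O-trimethylsilyl ether of 16 | COc1ccc(COC[C@]2(O[Si](C)(C)C)CC[C@H]3[C@H](C(OC)OC)C(=O)C=C[C@@H]23)cc1 | intermediate
16 | enone carrying the C14 dimethyl acetal on the α face of C10 | COc1ccc(COC[C@]2(O)CC[C@H]3[C@H](C(OC)OC)C(=O)C=C[C@@H]23)cc1 | intermediate
17 | 9β-allylic alcohol | COc1ccc(COC[C@]2(O)CC[C@H]3[C@H](C(OC)OC)[C@@H](O)C=C[C@@H]23)cc1 | intermediate
18 | 9α-allylic acetate | COc1ccc(COC[C@]2(O)CC[C@H]3[C@H](C(OC)OC)[C@H](OC(C)=O)C=C[C@@H]23)cc1 | intermediate
19 | ring-opened dialdehyde (C6 and C8 formyl groups on the cis-1,2-disubstituted cyclopentane) | COc1ccc(COC[C@]2(O)CC[C@@H]([C@H](C(OC)OC)[C@H](OC(C)=O)C=O)[C@H]2C=O)cc1 | intermediate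
20 | C6 aldehyde; C8 as 1,3-dimethylimidazolidin-2-yl aminal | COc1ccc(COC[C@]2(O)CC[C@@H]([C@H](C(OC)OC)[C@H](OC(C)=O)C3N(C)CCN3C)[C@H]2C=O)cc1 | intermediate
21 | [3-bromo-2-(methoxycarbonyl)allyl]indium dibromide | COC(=O)C(C[In](Br)Br)=CBr | intermediate
22 | bromohydrin: C6 alcohol configured as in the target; C7 bromide (both epimers); methyl 2-methylenebutanoate arm | COc1ccc(COC[C@]2(O)CC[C@@H]([C@H](C(OC)OC)[C@H](OC(C)=O)C3N(C)CCN3C)[C@H]2[C@@H](O)C(Br)C(=C)C(=O)OC)cc1 | intermediate
23 | 6-O-triethylsilyl ether of 22 | COc1ccc(COC[C@]2(O)CC[C@@H]([C@H](C(OC)OC)[C@H](OC(C)=O)C3N(C)CCN3C)[C@H]2[C@@H](O[Si](CC)(CC)CC)C(Br)C(=C)C(=O)OC)cc1 | intermediate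
24 | free C8 aldehyde of 23 | COc1ccc(COC[C@]2(O)CC[C@@H]([C@H](C(OC)OC)[C@H](OC(C)=O)C=O)[C@H]2[C@@H](O[Si](CC)(CC)CC)C(Br)C(=C)C(=O)OC)cc1 | intermediate
25 | allylindium dibromide of 24 (C6 cis to CH2In) | COc1ccc(COC[C@]2(O)CC[C@@H]([C@H](C(OC)OC)[C@H](OC(C)=O)C=O)[C@H]2[C@@H](O[Si](CC)(CC)CC)/C=C(\C[In](Br)Br)C(=O)OC)cc1 | intermediate
26 | cis-hydroazulene: 8β-OH; H-7α; 6α-OSiEt3; 9α-OAc; 10α-CH(OMe)2; 4β-OH; methyl acrylate on C7 | COC(=O)C(=C)[C@@H]1[C@H](O)[C@@H](OC(C)=O)[C@@H](C(OC)OC)[C@@H]2CC[C@@](O)(COCc3ccc(OC)cc3)[C@@H]2[C@H]1O[Si](CC)(CC)CC | intermediate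
27 | (R)-2-methylbutanoic acid | CC[C@@H](C)C(=O)O | starting material
28 | 8β-[(R)-2-methylbutanoyl] ester of 26 | COC(=O)C(=C)[C@@H]1[C@H](OC(=O)[C@H](C)CC)[C@@H](OC(C)=O)[C@@H](C(OC)OC)[C@@H]2CC[C@@](O)(COCc3ccc(OC)cc3)[C@@H]2[C@H]1O[Si](CC)(CC)CC | intermediate
29 | 6α-alcohol of 28 | COC(=O)C(=C)[C@@H]1[C@H](OC(=O)[C@H](C)CC)[C@@H](OC(C)=O)[C@@H](C(OC)OC)[C@@H]2CC[C@@](O)(COCc3ccc(OC)cc3)[C@@H]2[C@H]1O | intermediate
30 | 12,6α-lactone with acyclic C14 dimethyl acetal (C14 α on C10) | C=C1C(=O)O[C@H]2[C@H]1[C@H](OC(=O)[C@H](C)CC)[C@@H](OC(C)=O)[C@@H](C(OC)OC)[C@@H]1CC[C@@](O)(COCc3ccc(OC)cc3)[C@H]21 | intermediate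
31 | lactone with O4–C14 bridged cyclic methyl acetal (H-10 α); 15-O-(4-methoxybenzyl) | C=C1C(=O)O[C@H]2[C@H]1[C@H](OC(=O)[C@H](C)CC)[C@@H](OC(C)=O)[C@@H]1C(OC)O[C@@]3(COCc4ccc(OC)cc4)CC[C@@H]1[C@@H]23 | intermediate
32 | 15-alcohol of 31 | C=C1C(=O)O[C@H]2[C@H]1[C@H](OC(=O)[C@H](C)CC)[C@@H](OC(C)=O)[C@@H]1C(OC)O[C@@]3(CO)CC[C@@H]1[C@@H]23 | intermediate
33 | 15-O-trimethylsilyl ether of the target | C=C1C(=O)O[C@H]2[C@H]1[C@H](OC(=O)[C@H](C)CC)[C@@H](OC(C)=O)C1=CO[C@@]3(CO[Si](C)(C)C)CC[C@@H]1[C@@H]23 | intermediate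
34 | 9α-acetoxy-15-hydroxy-8β-[(R)-2-methylbutanoyloxy]-4β,14-epoxy-1αH,5αH-guaia-10(14),11(13)-dien-12,6α-olide | C=C1C(=O)O[C@H]2[C@H]1[C@H](OC(=O)[C@H](C)CC)[C@@H](OC(C)=O)C1=CO[C@@]3(CO)CC[C@@H]1[C@@H]23 | target

Total steps: 17. Longest linear sequence: 15 (steps 3–17, from but-3-en-2-one).

Steps most likely to fail

Step 13. The allylindium may add to the other face of the aldehyde, giving the C8 epimer, or may be lost by protonation before the ring closes. The fallback sets C8 by ketone reduction instead of by the C–C bond formation; it sets out from 23 and comes back at 26. The crude ring-closure product, whatever its share of the 8α-alcohol F1, would be oxidised with Dess–Martin periodinane (NaHCO3, CH2Cl2) to the single C8 ketone F2. Luche reduction (NaBH4, CeCl3, MeOH, −78 °C) should then deliver hydride to the α face, anti to the 7β side chain, and return 26.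

Step 17. The enol ether double bond sits at a bridgehead of the bicyclo[4.3.1] core, so after ionisation the oxocarbenium ion may revert instead of losing H-10, or the Lewis acid may ionise the allylic 9-acetate. The fallback replaces the Lewis-acid elimination by a neutral selenoxide syn-elimination; it sets out from 31 and comes back at 34. PPTS in acetone–water (40 °C) would hydrolyse the methyl acetal to the bridged lactol F3, and N-(phenylseleno)phthalimide with n-Bu3P would convert it into the anomeric phenyl selenide F4. Oxidation (H2O2, pyridine, THF, 0 → 25 °C) and elimination of the selenoxide towards H-10 would give the 15-O-(4-methoxybenzyl) enol ether F5, and DDQ (pH 7 buffer, 0 °C) would release 34.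

Step 15. Under equilibrating acid the C10 centre may fail to epimerise, or the transient enol ether may lose the allylic acetate, so the bridged acetal may not form. The fallback sets C10 kinetically and stepwise; it sets out from 28 and comes back at 31. HF·pyridine (pyridine, THF, 0 °C) would give 29, and catalytic CSA in CH2Cl2 would lactonise it to 30, both now isolated. TMSOTf and i-Pr2NEt (−78 °C) would eliminate methanol to the exocyclic methyl enol ether F6 (C10 planar, C4 oxygen silylated). PPTS with two equivalents of methanol in CH2Cl2 would then free the C4 hydroxyl and add it across the enol ether to give 31.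

Further compounds
F1 | step 13 | 8α-alcohol (C8 epimer of 26) | COC(=O)C(=C)[C@@H]1[C@@H](O)[C@@H](OC(C)=O)[C@@H](C(OC)OC)[C@@H]2CC[C@@](O)(COCc3ccc(OC)cc3)[C@@H]2[C@H]1O[Si](CC)(CC)CC
F2 | step 13 | C8 ketone of 26 | COC(=O)C(=C)[C@@H]1C(=O)[C@@H](OC(C)=O)[C@@H](C(OC)OC)[C@@H]2CC[C@@](O)(COCc3ccc(OC)cc3)[C@@H]2[C@H]1O[Si](CC)(CC)CC
F3 | step 17 | bridged C14 lactol of 31 | C=C1C(=O)O[C@H]2[C@H]1[C@H](OC(=O)[C@H](C)CC)[C@@H](OC(C)=O)[C@@H]1C(O)O[C@@]3(COCc4ccc(OC)cc4)CC[C@@H]1[C@@H]23
F4 | step 17 | C14 phenyl selenide of 31 | C=C1C(=O)O[C@H]2[C@H]1[C@H](OC(=O)[C@H](C)CC)[C@@H](OC(C)=O)[C@@H]1C([Se]c4ccccc4)O[C@@]3(COCc5ccc(OC)cc5)CC[C@@H]1[C@@H]23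
F5 | step 17 | 15-O-(4-methoxybenzyl) ether of the target | C=C1C(=O)O[C@H]2[C@H]1[C@H](OC(=O)[C@H](C)CC)[C@@H](OC(C)=O)C1=CO[C@@]3(COCc4ccc(OC)cc4)CC[C@@H]1[C@@H]23
F6 | step 15 | exocyclic C10=C14 methyl enol ether lactone with 4-O-trimethylsilyl group | C=C1C(=O)O[C@H]2[C@H]1[C@H](OC(=O)[C@H](C)CC)[C@@H](OC(C)=O)C(=COC)[C@@H]1CC[C@@](O[Si](C)(C)C)(COCc3ccc(OC)cc3)[C@H]21
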